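Everything rests on cutting ring B at two adjacent carbons at once: the C1'–carbonyl bond and the C6'–oxygen bond. An aryne spanning C1' and C6' inserts into the C–O bond of the hindered ring A carboxylic acid (carboxyl on C2, between the C1 ester and the C3 methoxy group). One operation therefore sets both the diaryl ketone and its ortho phenol. The feature exploited is the C2' oxygen of ring B, which flanks the aryne and fixes the orientation of addition. The precursors are an orcinol-derived 2-silylaryl triflate with a MOM ether beside silicon and a MOM-protected phthalic half ester. Deprotection and one chlorination at C3'/C5' finish the synthesis.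

Key step: step 12

Remark on the chemistry:
- Ring A locants: C1 carries CO2Me, C2 the ketone, C3 OMe and C5 OH.
- Ring B locants: C1' carries the ketone, C2' and C6' the oxygens and C4' the methyl group.
- The target is achiral, so no stereocentre has to be set.
- Orcinol is used in anhydrous form.

**Ring B: aryne precursor**

Step 1
Reactants: 1 orcinol
Product: 2 3-(methoxymethoxy)-5-methylphenol
Conditions: MOMCl (1.0 equiv), iPr2NEt (1.2 equiv), THF, 0 °C to rt; chromatography
Reagents that add atoms: chloromethyl methyl ether (MOMCl), COCCl
Why: Williamson-type O-alkylation of one of two equivalent phenols with a single equivalent of MOMCl should give the mono-acetal as the main part of a statistical mixture that chromatography resolves, and unreacted 1 is recycled.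

Step 2
Reactants: 2 3-(methoxymethoxy)-5-methylphenol
Product: 3 3-(methoxymethoxy)-5-methylphenyl N-isopropylcarbamate
Conditions: iPrNCO (1.5 equiv), Et3N (0.2 equiv), CH2Cl2, rt
Reagents that add atoms: isopropyl isocyanate, CC(C)N=C=O
Why: Base-catalysed addition of the phenol to the isocyanate (carbamoylation) installs a strong ortho-directing group that mild base can remove later.

Step 3
Reactants: 3 3-(methoxymethoxy)-5-methylphenyl N-isopropylcarbamate
Product: 7 3-(methoxymethoxy)-5-methyl-2-(trimethylsilyl)phenyl N-isopropylcarbamate, via N-silyl carbamate 4 (not isolated), via C2 aryllithium 5 (not isolated), via N-silyl C-silyl carbamate 6 (not isolated)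
Conditions: TBSOTf (1.1 equiv), TMEDA (1.1 equiv), Et2O, 0 °C to rt; then TMEDA (2 equiv), n-BuLi (2 equiv), −78 °C; TMSCl (3 equiv), −78 °C to rt; brief cold aq NaHSO4 work-up
Reagents that add atoms: chlorotrimethylsilane (TMSCl), C[Si](C)(C)Cl; tert-butyldimethylsilyl trifluoromethanesulfonate (TBSOTf), CC(C)(C)[Si](C)(C)OS(=O)(=O)C(F)(F)F (its silyl group is carried only by 4, 5 and 6)
Why: This is a directed ortho-metalation in which transient N-silylation masks the N–H, the carbamate and MOM ether together steer n-BuLi to the C2 hydrogen between them, TMSCl traps the aryllithium and work-up hydrolyses the labile N–Si bond, the aryl MOM ether being inert to an amine-buffered silyl triflate in ether.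

Step 4
Reactants: 7 3-(methoxymethoxy)-5-methyl-2-(trimethylsilyl)phenyl N-isopropylcarbamate
Product: 9 3-(methoxymethoxy)-5-methyl-2-(trimethylsilyl)phenyl trifluoromethanesulfonate, via silylphenol 8 (not isolated)
Conditions: Et2NH (1.2 equiv), DBU (1.5 equiv), MeCN, 40 °C; then PhNTf2 (1.5 equiv), rt
Reagents that add atoms: N-phenylbis(trifluoromethanesulfonimide) (PhNTf2), O=S(=O)(N(c1ccccc1)S(=O)(=O)C(F)(F)F)C(F)(F)F
Why: DBU deprotonates the N–H carbamate, which fragments by E1cB elimination to the phenoxide and isopropyl isocyanate (scavenged by Et2NH), and PhNTf2 sulfonylates the phenoxide in the same flask, so the acid-sensitive silylphenol is never handled.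

**Ring A: acid**

Step 5
Reactants: 10 1,1-dimethoxyethene (2.1 equiv); 11 acetyl chloride (1.0 equiv)
Product: 12 4,4-dimethoxybut-3-en-2-one
Conditions: Et2O, 0 °C to reflux; distillation
Reagents that add atoms: none
Why: C-acylation of the electron-rich ketene acetal gives a dioxocarbenium ion whose acidic α-proton is taken by the second equivalent of 10, which is the established route to acylketene acetals.

Step 6
Reactants: 12 4,4-dimethoxybut-3-en-2-one
Product: 13 1,1-dimethoxy-3-(trimethylsilyloxy)buta-1,3-diene
Conditions: TMSCl (1.3 equiv), Et3N (1.5 equiv), ZnCl2 (3 mol %), toluene, 40 °C; filtration, distillation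
Reagents that add atoms: chlorotrimethylsilane (TMSCl), C[Si](C)(C)Cl
Why: Soft enolisation of the only enolisable position (the acetyl methyl group) followed by O-silylation gives the 2-silyloxydiene, as in the standard preparation of oxygenated Diels–Alder dienes.

Step 7
Reactants: 13 1,1-dimethoxy-3-(trimethylsilyloxy)buta-1,3-diene; 14 dimethyl acetylenedicarboxylate
Product: 17 dimethyl 5-hydroxy-3-methoxyphthalate, via Diels–Alder adduct 15 (not isolated), via aryl silyl ether 16 (not isolated)
Conditions: toluene, 0 °C to 80 °C; then 0.1 M HCl, THF, rt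
Reagents that add atoms: none
Why: The Diels–Alder reaction of the very electron-rich diene with the symmetrical electron-poor alkyne raises no regiochemical question, and adduct 15 aromatises by loss of methanol before mild acid removes silicon, leaving the C3 methyl ether and C5 phenol already differentiated.

Step 8
Reactants: 17 dimethyl 5-hydroxy-3-methoxyphthalate
Product: 18 dimethyl 3-methoxy-5-(methoxymethoxy)phthalate
Conditions: MOMCl (1.3 equiv), iPr2NEt (1.6 equiv), CH2Cl2, 0 °C to rt
Reagents that add atoms: chloromethyl methyl ether (MOMCl), COCCl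
Why: O-alkylation of the only free phenol masks the one group of ring A that would otherwise add to the aryne.

Step 9
Reactants: 18 dimethyl 3-methoxy-5-(methoxymethoxy)phthalate
Product: 19 3-methoxy-5-(methoxymethoxy)phthalic acid
Conditions: KOH (6 equiv), MeOH–H2O 3:1, reflux; then cold 1 M HCl to pH 3, EtOAc extraction
Reagents that add atoms: potassium hydroxide, [K+].[OH-]
Why: Saponification with excess hot hydroxide cleaves both esters, including the hindered C2 ester, while the MOM acetal is base-stable and tolerates a brief cold acidification.

Step 10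
Reactants: 19 3-methoxy-5-(methoxymethoxy)phthalic acid
Product: 20 3-methoxy-5-(methoxymethoxy)phthalic anhydride
Conditions: DCC (1.05 equiv), CH2Cl2, 0 °C to rt; filtration
Reagents that add atoms: none
Why: Carbodiimide dehydration of an ortho-diacid closes the five-membered anhydride under neutral conditions that leave the acetal untouched.

Step 11
Reactants: 20 3-methoxy-5-(methoxymethoxy)phthalic anhydride
Product: 21 2-methoxy-6-(methoxycarbonyl)-4-(methoxymethoxy)benzoic acid
Conditions: NaOMe (1.05 equiv), MeOH–THF, −20 °C to 0 °C; then cold 1 M HCl to pH 3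
Reagents that add atoms: sodium methoxide, [Na+].[O-]C
Why: In this regioselective anhydride alcoholysis methoxide should attack the C1 carbonyl, which is unhindered and only meta to both oxygen donors, rather than the C2 carbonyl, which is shielded by the C3 methoxy group and deactivated by ortho and para oxygen lone pairs, so the free acid ends up on C2.

**Union and endgame**

Step 12
Reactants: 9 3-(methoxymethoxy)-5-methyl-2-(trimethylsilyl)phenyl trifluoromethanesulfonate; 21 2-methoxy-6-(methoxycarbonyl)-4-(methoxymethoxy)benzoic acid
Product: 25 methyl 2-[2-hydroxy-6-(methoxymethoxy)-4-methylbenzoyl]-3-methoxy-5-(methoxymethoxy)benzoate, via 3-(methoxymethoxy)-5-methylbenzyne 22 (not isolated), via C1' aryl anion ester 23 (not isolated), via four-membered alkoxide 24 (not isolated)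
Conditions: 9 (1.5 equiv), dry CsF (4 equiv), THF (0.02 M), sealed vessel, 125 °C, 24 h; aq NH4Cl work-up
Reagents that add atoms: none
Why: Fluoride attacks silicon in 9 and triflate leaves, giving aryne 22, whose C1'–C6' triple bond is polarised by the σ-withdrawing C2' OMOM group, so the cesium carboxylate of 21 bonds through oxygen to the remote C6' and the charge develops at C1', next to that oxygen (23). The C1' anion then attacks the adjacent ester carbonyl (4-exo-trig) to give the strained alkoxide 24, which opens by C–O cleavage to the ketone and the C6' phenoxide. This is the known fluoride-induced insertion of arynes into the C–O bond of carboxylic acids, in effect an O-arylation followed by an anionic Fries-type 1,3-acyl shift, and it is established for benzoic acids and 3-alkoxybenzynes in hot THF. The four-membered ring is transient, so no ring remains in 25, and no stereocentre is formed. Two selectivities are needed: the orientation of addition, secured by the alkoxy group flanking the aryne, and acyl capture of the anion ahead of protonation or attack on the C1 methyl ester, favoured by proximity (four-membered against seven-membered transition state), a non-acidic solvent, high dilution and dry CsF. The di-ortho-substituted carbonyl of 21 is the weak point, which is why 9 is used in excess.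

Step 13
Reactants: 25 methyl 2-[2-hydroxy-6-(methoxymethoxy)-4-methylbenzoyl]-3-methoxy-5-(methoxymethoxy)benzoate
Product: 26 sulochrin, methyl 2-(2,6-dihydroxy-4-methylbenzoyl)-5-hydroxy-3-methoxybenzoate
Conditions: HCl (0.5 M in MeOH), 45 °C
Reagents that add atoms: none
Why: Acid-catalysed acetal exchange with methanol removes both aryl MOM ethers, while ester exchange is degenerate in methanol and the aryl methyl ether and diaryl ketone are inert.

Step 14
Reactants: 26 sulochrin
Product: 27 monochlorosulochrin, methyl 2-(3-chloro-2,6-dihydroxy-4-methylbenzoyl)-5-hydroxy-3-methoxybenzoate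
Conditions: NCS (1.0 equiv, in portions), MeCN, 0 °C to rt
Reagents that add atoms: N-chlorosuccinimide (NCS), O=C1CCC(=O)N1Cl
Why: In this electrophilic aromatic chlorination C3' and C5' are equivalent and each is ortho to one hydroxyl, para to the other and ortho to the methyl group, whereas the open positions of ring A lie ortho or para to the deactivating ester, so one equivalent of NCS should chlorinate ring B once.

**Compound list**

1 | orcinol (5-methylbenzene-1,3-diol) | Cc1cc(O)cc(O)c1 | starting material
2 | 3-(methoxymethoxy)-5-methylphenol | COCOc1cc(C)cc(O)c1 | intermediate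
3 | 3-(methoxymethoxy)-5-methylphenyl N-isopropylcarbamate | CC(C)NC(=O)Oc1cc(C)cc(OCOC)c1 | intermediate
4 | 3-(methoxymethoxy)-5-methylphenyl N-(tert-butyldimethylsilyl)-N-isopropylcarbamate | CC(C)N(C(=O)Oc1cc(C)cc(OCOC)c1)[Si](C)(C)C(C)(C)C | intermediate
5 | C2-lithiated derivative of 4 (lithium between the carbamate oxygen and the MOM ether) | CC(C)N(C(=O)Oc1cc(C)cc(OCOC)c1[Li])[Si](C)(C)C(C)(C)C | intermediate
6 | 3-(methoxymethoxy)-5-methyl-2-(trimethylsilyl)phenyl N-(tert-butyldimethylsilyl)-N-isopropylcarbamate | CC(C)N(C(=O)Oc1cc(C)cc(OCOC)c1[Si](C)(C)C)[Si](C)(C)C(C)(C)C | intermediate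
7 | 3-(methoxymethoxy)-5-methyl-2-(trimethylsilyl)phenyl N-isopropylcarbamate | CC(C)NC(=O)Oc1cc(C)cc(OCOC)c1[Si](C)(C)C | intermediate
8 | 3-(methoxymethoxy)-5-methyl-2-(trimethylsilyl)phenol | COCOc1cc(C)cc(O)c1[Si](C)(C)C | intermediate
9 | 3-(methoxymethoxy)-5-methyl-2-(trimethylsilyl)phenyl trifluoromethanesulfonate | COCOc1cc(C)cc(OS(=O)(=O)C(F)(F)F)c1[Si](C)(C)C | intermediate
10 | 1,1-dimethoxyethene | C=C(OC)OC | starting material
11 | acetyl chloride | CC(=O)Cl | starting material
12 | 4,4-dimethoxybut-3-en-2-one | CC(=O)C=C(OC)OC | intermediate
13 | 1,1-dimethoxy-3-(trimethylsilyloxy)buta-1,3-diene | C=C(O[Si](C)(C)C)C=C(OC)OC | intermediate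
14 | dimethyl acetylenedicarboxylate | COC(=O)C#CC(=O)OC | starting material
15 | dimethyl 3,3-dimethoxy-5-(trimethylsilyloxy)cyclohexa-1,4-diene-1,2-dicarboxylate | COC(=O)C1=C(C(=O)OC)C(OC)(OC)C=C(O[Si](C)(C)C)C1 | intermediate
16 | dimethyl 3-methoxy-5-(trimethylsilyloxy)phthalate | COC(=O)c1cc(O[Si](C)(C)C)cc(OC)c1C(=O)OC | intermediate
17 | dimethyl 5-hydroxy-3-methoxyphthalate | COC(=O)c1cc(O)cc(OC)c1C(=O)OC | intermediate
18 | dimethyl 3-methoxy-5-(methoxymethoxy)phthalate | COCOc1cc(OC)c(C(=O)OC)c(C(=O)OC)c1 | intermediate
19 | 3-methoxy-5-(methoxymethoxy)phthalic acid | COCOc1cc(OC)c(C(=O)O)c(C(=O)O)c1 | intermediate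
20 | 3-methoxy-5-(methoxymethoxy)phthalic anhydride (4-methoxy-6-(methoxymethoxy)-2-benzofuran-1,3-dione) | COCOc1cc(OC)c2C(=O)OC(=O)c2c1 | intermediate
21 | 2-methoxy-6-(methoxycarbonyl)-4-(methoxymethoxy)benzoic acid | COC(=O)c1cc(OCOC)cc(OC)c1C(=O)O | intermediate
22 | 3-(methoxymethoxy)-5-methylbenzyne | COCOC1=CC(C)=CC#C1 | intermediate
23 | cesium salt of the C1' carbanion of 3-(methoxymethoxy)-5-methylphenyl 2-methoxy-6-(methoxycarbonyl)-4-(methoxymethoxy)benzoate (charge between the two ring B oxygens) | COC(=O)c1cc(OCOC)cc(OC)c1C(=O)Oc1cc(C)cc(OCOC)[c-]1.[Cs+] | intermediate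
24 | cesium 2-[2-methoxy-6-(methoxycarbonyl)-4-(methoxymethoxy)phenyl]-3-(methoxymethoxy)-5-methyl-2H-benzo[b]oxet-2-olate | COC(=O)c1cc(OCOC)cc(OC)c1C1([O-])Oc2cc(C)cc(OCOC)c12.[Cs+] | intermediate
25 | methyl 2-[2-hydroxy-6-(methoxymethoxy)-4-methylbenzoyl]-3-methoxy-5-(methoxymethoxy)benzoate | COC(=O)c1cc(OCOC)cc(OC)c1C(=O)c1c(O)cc(C)cc1OCOC | intermediate
26 | sulochrin, methyl 2-(2,6-dihydroxy-4-methylbenzoyl)-5-hydroxy-3-methoxybenzoate | COC(=O)c1cc(O)cc(OC)c1C(=O)c1c(O)cc(C)cc1O | intermediate
27 | monochlorosulochrin, methyl 2-(3-chloro-2,6-dihydroxy-4-methylbenzoyl)-5-hydroxy-3-methoxybenzoate | COC(=O)c1cc(O)cc(OC)c1C(=O)c1c(O)cc(C)c(Cl)c1O | target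

**Step count**

- Total step count: 14.
- Longest linear sequence: 10 steps (steps 5 to 14, from 10 and 11 to 27). The ring B branch contributes 4 steps up to 9.

**Steps most likely to fail**

1. Step 12.
What may go wrong:
- protonation of the C1' anion before acyl transfer;
- sluggish attack on the di-ortho-substituted carbonyl;
- diversion of the anion to the C1 methyl ester;
- scrambling of the half ester through anhydride formation at 125 °C;
- further arylation of the product phenoxide by excess aryne.

The fallback sets out from 1 and 21 and returns at 26. Orcinol 1 is alkylated on both phenols (excess MOMCl, iPr2NEt) to 1,3-bis(methoxymethoxy)-5-methylbenzene F1. n-BuLi (THF, 0 °C) metalates this between the two acetal oxygens to [2,6-bis(methoxymethoxy)-4-methylphenyl]lithium F2. Acid 21 is converted under neutral conditions with 1-chloro-N,N,2-trimethylprop-1-en-1-amine (CH2Cl2, 0 °C) into methyl 2-(chlorocarbonyl)-3-methoxy-5-(methoxymethoxy)benzoate F3, which is used at once. Slow addition of F2 at −78 °C should stop at methyl 2-[2,6-bis(methoxymethoxy)-4-methylbenzoyl]-3-methoxy-5-(methoxymethoxy)benzoate F4, because the acid chloride reacts far faster than the methyl ester and the crowded ketone resists a second addition. The conditions of step 13 then remove all three MOM groups and give 26. The ring B–carbonyl bond is thus made by intermolecular acylation of a preformed aryl anion that already carries both ring B oxygens, with no aryne and no acyl shift.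

2. Step 14.
What may go wrong: a second chlorination of ring B, competing attack on ring A, or oxidative coupling between the two rings.

The fallback sets out from 25 and returns at 27, moving the chlorination ahead of the deprotection. In 25 the C6' hydroxyl is the only free phenol and it has a single open ortho position, C5'. A phenol-directed ortho-chlorination (SO2Cl2, catalytic 2,2,6,6-tetramethylpiperidine, toluene, 0 °C) should therefore deliver one chlorine and stop. The product is methyl 2-[3-chloro-2-hydroxy-6-(methoxymethoxy)-4-methylbenzoyl]-3-methoxy-5-(methoxymethoxy)benzoate F5. The capped ring A phenol cannot take part in oxidative coupling, and partial loss of a MOM group is harmless at this point. HCl in MeOH as in step 13 then gives 27.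

3. Step 11.
What may go wrong: loss of regiocontrol in the ring opening, or equilibration of the two half esters through the anhydride.

The fallback sets out from 17 and returns at 21. It differentiates the carboxyl groups by their rates of acid-catalysed esterification rather than by anhydride opening. Diester 17 is saponified (KOH, aq MeOH, reflux, then HCl) to 5-hydroxy-3-methoxyphthalic acid F6. Fischer esterification (MeOH, catalytic H2SO4, reflux) should esterify only the C1 carboxyl, because a carboxyl with two ortho substituents resists this reaction. This gives 4-hydroxy-2-methoxy-6-(methoxycarbonyl)benzoic acid F7. MOMCl (2.5 equiv) with iPr2NEt then caps both the phenol and the acid to give 2-(methoxymethyl) 1-methyl 3-methoxy-5-(methoxymethoxy)phthalate F8. The acyloxymethyl ether of F8 ionises far more readily than the aryl MOM ether, so it is removed selectively with pyridinium p-toluenesulfonate in MeOH at rt, giving 21.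

**Further compounds**

F1 | step 12 | 1,3-bis(methoxymethoxy)-5-methylbenzene | COCOc1cc(C)cc(OCOC)c1
F2 | step 12 | [2,6-bis(methoxymethoxy)-4-methylphenyl]lithium | COCOc1cc(C)cc(OCOC)c1[Li]
F3 | step 12 | methyl 2-(chlorocarbonyl)-3-methoxy-5-(methoxymethoxy)benzoate | COC(=O)c1cc(OCOC)cc(OC)c1C(Cl)=O
F4 | step 12 | methyl 2-[2,6-bis(methoxymethoxy)-4-methylbenzoyl]-3-methoxy-5-(methoxymethoxy)benzoate | COC(=O)c1cc(OCOC)cc(OC)c1C(=O)c1c(OCOC)cc(C)cc1OCOC
F5 | step 14 | methyl 2-[3-chloro-2-hydroxy-6-(methoxymethoxy)-4-methylbenzoyl]-3-methoxy-5-(methoxymethoxy)benzoate | COC(=O)c1cc(OCOC)cc(OC)c1C(=O)c1c(O)c(Cl)c(C)cc1OCOC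
F6 | step 11 | 5-hydroxy-3-methoxyphthalic acid | COc1cc(O)cc(C(=O)O)c1C(=O)O
F7 | step 11 | 4-hydroxy-2-methoxy-6-(methoxycarbonyl)benzoic acid | COC(=O)c1cc(O)cc(OC)c1C(=O)O
F8 | step 11 | 2-(methoxymethyl) 1-methyl 3-methoxy-5-(methoxymethoxy)phthalate | COCOC(=O)c1c(OC)cc(OCOC)cc1C(=O)OC
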